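**Plan**

1. Numbering (drimane): ring A = C1–C5 and C10 (C3 ketone, C4 gem-dimethyl); ring B = C5–C10 (C7=C8, methyl on C8); C11 = the OCH2 carbon on C9.
2. Cuts, last to first: O–C11 (Mitsunobu with isofraxidin); C9–C11 and the C7=C8 position (1,4-addition, enolate trapped); C8–C9 (aldol condensation, ring B); C2–C3 and C4–C5 together (ring A); C5=C6 (Wittig); C10–C1 (Michael).
3. Enabling feature: in ring A the C3 carbonyl sits next to the fully substituted C4(CH3)2, so C3–C4 is a dimethylketene unit (electrophilic at C3, then an enolate at C4). C2 is α to C3 and can carry a removable malonate anion; C5 is β to the C7 carbonyl of ring B and can be the Michael terminus.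
4. Forward: acyclic enone–malonate 10 → ring A by an anionic [4+2] with dimethylketene (C2→C3, then C4→C5) → ring B by aldol condensation → vinyl (C11) on C9 with enol triflate → CH2OH, C7=C8, loss of the two esters → aryl ether.
5. Stereochemistry: C10 from an enantioselective Michael addition (step 2); C5 in the key step, trans to the C9 arm (chair transition state, bulky dioxanyl acetal equatorial); C9 by cuprate attack anti to the axial C10 methyl group.
6. Helpers: malonate esters on C2 (make C2 acidic, shield the C3 ketone; removed in step 12); dioxane acetal on C9 (masks the aldehyde, steers C5; removed in step 8); thioester (latent C5 aldehyde, step 4); enol triflate (step 11).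

Key step: step 7

Remark: 4 (stabilised, distilled before use), 9 and isofraxidin 25 are taken as catalogue compounds; the quinine- or quinidine-series catalyst in step 2 is the one that gives the (R)-adduct.

**Route**

Step 1
Reactants: 1 S-ethyl propanethioate; 2 ethyl formate
Product: 3 S-ethyl 2-methyl-3-oxopropanethioate
Conditions: LiN(i-Pr)2 (1.1 equiv), THF, −78 °C; then 2 (1.5 equiv), −78 → −20 °C; aq. HCl
Reagents that add atoms: none
Why: Crossed Claisen formylation of the thioester lithium enolate, in which the α-formyl thioester is deprotonated by the released ethoxide as it forms and so cannot react a second time.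

Step 2
Reactants: 3 S-ethyl 2-methyl-3-oxopropanethioate; 4 dimethyl 2-methylidenepropanedioate
Product: 5 dimethyl 2-[(2R)-3-(ethylsulfanyl)-2-formyl-2-methyl-3-oxopropyl]propanedioate
Conditions: quinine-derived bifunctional squaramide catalyst (5 mol %), toluene, −40 °C
Reagents that add atoms: none
Why: Enantioselective Michael addition of an α-substituted 1,3-dicarbonyl donor to a doubly activated alkene under bifunctional cinchona catalysis, in which the catalyst-bound, hydrogen-bonded enolate is attacked on one face and the quaternary stereocenter (R) is set.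

Step 3
Reactants: 5 dimethyl 2-[(2R)-3-(ethylsulfanyl)-2-formyl-2-methyl-3-oxopropyl]propanedioate; 6 2,2-dimethylpropane-1,3-diol
Product: 7 dimethyl 2-[(2R)-2-(5,5-dimethyl-1,3-dioxan-2-yl)-3-(ethylsulfanyl)-2-methyl-3-oxopropyl]propanedioate
Conditions: pyridinium p-toluenesulfonate (cat.), benzene, reflux, Dean–Stark
Reagents that add atoms: none
Why: Acid-catalysed acetalization is selective for the aldehyde (thioester and esters do not react) and installs the branched cyclic acetal that later masks C9 and steers the ring closure.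

Step 4
Reactants: 7 dimethyl 2-[(2R)-2-(5,5-dimethyl-1,3-dioxan-2-yl)-3-(ethylsulfanyl)-2-methyl-3-oxopropyl]propanedioate
Product: 8 dimethyl 2-[(2S)-2-(5,5-dimethyl-1,3-dioxan-2-yl)-2-methyl-3-oxopropyl]propanedioate
Conditions: Et3SiH (3 equiv), Pd/C (5 mol % Pd), acetone, rt
Reagents that add atoms: none
Why: Fukuyama reduction (oxidative addition of zerovalent palladium into the C–S bond, hydride transfer from the silane) converts the thioester into the aldehyde and leaves the methyl esters and the acetal untouched.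

Step 5
Reactants: 8 dimethyl 2-[(2S)-2-(5,5-dimethyl-1,3-dioxan-2-yl)-2-methyl-3-oxopropyl]propanedioate; 9 1-(triphenyl-λ5-phosphanylidene)butan-2-one
Product: 10 dimethyl 2-[(2S,3E)-2-(5,5-dimethyl-1,3-dioxan-2-yl)-2-methyl-5-oxohept-3-en-1-yl]propanedioate
Conditions: toluene, 100 °C
Reagents that add atoms: none
Why: Wittig olefination with the stabilised keto ylide is specific for the aldehyde and should give the (E)-enone.

Step 6
Reactants: 11 2-bromo-2-methylpropanoyl bromide
Product: 12 dimethylketene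
Conditions: Zn dust, ethyl acetate, reflux under N2; 12 co-distilled as an ethyl acetate solution and used at once
Reagents that add atoms: none
Why: Zinc dehalogenation of the α-bromo acyl bromide (Staudinger ketene synthesis) gives dimethylketene, which is distilled out as it forms so that it cannot dimerise.

Step 7
Reactants: 10 dimethyl 2-[(2S,3E)-2-(5,5-dimethyl-1,3-dioxan-2-yl)-2-methyl-5-oxohept-3-en-1-yl]propanedioate; 12 dimethylketene
Product: 16 dimethyl (4R,5S)-5-(5,5-dimethyl-1,3-dioxan-2-yl)-3,3,5-trimethyl-2-oxo-4-(2-oxobutyl)cyclohexane-1,1-dicarboxylate, via sodium malonate 13 (not isolated), via acyl enolate 14 (not isolated), via ring-closed enolate 15 (not isolated)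
Conditions: NaH (1.0 equiv), THF (0.02 M), 0 °C until H2 evolution stops; then 12 (1.05 equiv, added over 1 h), −78 °C; −78 → −20 °C; AcOH (1.2 equiv), −78 °C
Reagents that add atoms: none
Why: Proposed new method: the sodium malonate 13 (C2) should add to the central carbon of dimethylketene (C3), a C-acylation that creates the tetrasubstituted enolate 14 regiospecifically at C4 with no base present that could touch the enone, and this enolate should then add to the tethered enone at C5, which closes ring A and forms the C2–C3 and C4–C5 bonds in one flask event. The closest known reactions are the C-acylation of malonate and other carbanions by ketenes to give regiodefined enolates, and base-mediated Michael-initiated [4+2] annulations. Ring A closes in a 6-(enolendo)-exo-trig Michael mode. The new stereocenter C5 is set relative to C10 in a chair-like transition state in which the enone chain on C5 and the branched dioxanyl group on C10 are both equatorial and the C10 methyl group is axial, because an axial dioxanyl group would clash with the syn-axial ester on C2 and methyl group on C4; this places the C6 and C9 arms trans, as the later trans ring fusion needs. The step needs C- over O-selectivity twice (O-acylation of the malonate and oxa-Michael addition of 14 are reversible and should drain into the C–C bonded product) and mono-addition of the ketene (one equivalent, slow addition at −78 °C, cold acidic quench so that enolate 15 cannot attack a malonate ester). The malonate anion itself has no ring-forming escape, since reaching C5 would need a four-membered ring and reaching C7 a six-membered ring that contains the E double bond.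

Step 8
Reactants: 16 dimethyl (4R,5S)-5-(5,5-dimethyl-1,3-dioxan-2-yl)-3,3,5-trimethyl-2-oxo-4-(2-oxobutyl)cyclohexane-1,1-dicarboxylate
Product: 18 dimethyl (4aR,8aR)-4,4,7,8a-tetramethyl-3,6-dioxo-3,4,4a,5,6,8a-hexahydronaphthalene-2,2(1H)-dicarboxylate, via keto aldehyde 17 (not isolated)
Conditions: 2 M aq. HCl/THF (1:4), 55 °C
Reagents that add atoms: none
Why: Aqueous acid hydrolyses the acetal, and the freed C9 aldehyde should undergo intramolecular aldol condensation with the enol at C8 of the ethyl ketone (the only enol carbon that reaches it through a six-membered ring), closing ring B as the trans-fused enone without touching C5 or C10.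

Step 9
Reactants: 18 dimethyl (4aR,8aR)-4,4,7,8a-tetramethyl-3,6-dioxo-3,4,4a,5,6,8a-hexahydronaphthalene-2,2(1H)-dicarboxylate
Product: 20 dimethyl (4aR,8S,8aS)-8-ethenyl-4,4,7,8a-tetramethyl-3-oxo-6-[(trifluoromethanesulfonyl)oxy]-3,4,4a,5,8,8a-hexahydronaphthalene-2,2(1H)-dicarboxylate, via magnesium enolate 19 (not isolated)
Conditions: CH2=CHMgBr (3 equiv), CuBr·SMe2 (1.5 equiv), THF, −78 → −30 °C; then PhNTf2 (2 equiv), −78 °C → rt; aq. NH4Cl
Reagents that add atoms: vinylmagnesium bromide, C=C[Mg]Br; N-phenylbis(trifluoromethanesulfonimide), O=S(=O)(N(c1ccccc1)S(=O)(=O)C(F)(F)F)C(F)(F)F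
Why: Cuprate 1,4-addition should put the vinyl group (the future C11) on C9 by axial attack anti to the axial C10 methyl group (the known course for steroidal 1-en-3-ones, which give 1α-substituted products), and the regiodefined magnesium enolate is trapped on oxygen as the C7=C8 enol triflate.

Step 10
Reactants: 20 dimethyl (4aR,8S,8aS)-8-ethenyl-4,4,7,8a-tetramethyl-3-oxo-6-[(trifluoromethanesulfonyl)oxy]-3,4,4a,5,8,8a-hexahydronaphthalene-2,2(1H)-dicarboxylate
Product: 22 dimethyl (4aR,8S,8aS)-8-(hydroxymethyl)-4,4,7,8a-tetramethyl-3-oxo-6-[(trifluoromethanesulfonyl)oxy]-3,4,4a,5,8,8a-hexahydronaphthalene-2,2(1H)-dicarboxylate, via aldehyde 21 (not isolated)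
Conditions: O3, CH2Cl2/MeOH (4:1), −78 °C, stopped at first persistent blue colour; then NaBH4 (3 equiv), −78 → 0 °C
Reagents that add atoms: ozone, [O-][O+]=O
Why: Ozone should cleave only the monosubstituted alkene (the enol triflate alkene is electron-poor) and borohydride reduces the aldehyde at once to the primary alcohol, while the C3 ketone between two quaternary carbons is too hindered to be reduced.

Step 11
Reactants: 22 dimethyl (4aR,8S,8aS)-8-(hydroxymethyl)-4,4,7,8a-tetramethyl-3-oxo-6-[(trifluoromethanesulfonyl)oxy]-3,4,4a,5,8,8a-hexahydronaphthalene-2,2(1H)-dicarboxylate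
Product: 23 dimethyl (4aR,8R,8aS)-8-(hydroxymethyl)-4,4,7,8a-tetramethyl-3-oxo-3,4,4a,5,8,8a-hexahydronaphthalene-2,2(1H)-dicarboxylate
Conditions: Pd(OAc)2 (5 mol %), PPh3 (10 mol %), n-Bu3N (3 equiv), HCO2H (2 equiv), DMF, 60 °C
Reagents that add atoms: none
Why: Palladium-catalysed formate reduction of the enol triflate (oxidative addition to zerovalent palladium, formate exchange, loss of CO2, reductive elimination) replaces OTf by H and leaves the C7=C8 double bond where the enolate trapping put it.

Step 12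
Reactants: 23 dimethyl (4aR,8R,8aS)-8-(hydroxymethyl)-4,4,7,8a-tetramethyl-3-oxo-3,4,4a,5,8,8a-hexahydronaphthalene-2,2(1H)-dicarboxylate
Product: 24 (4aS,5R,8aR)-5-(hydroxymethyl)-1,1,4a,6-tetramethyl-3,4,4a,5,8,8a-hexahydronaphthalen-2(1H)-one
Conditions: LiCl (4 equiv), H2O (4 equiv), DMSO, 150 °C
Reagents that add atoms: none
Why: Double Krapcho dealkoxycarbonylation (chloride demethylates each ester and the carboxylate loses CO2 through a stabilised enolate) removes the two helper esters from C2 under neutral conditions that spare the alkene, the alcohol and the C9 stereocenter.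

Step 13
Reactants: 24 (4aS,5R,8aR)-5-(hydroxymethyl)-1,1,4a,6-tetramethyl-3,4,4a,5,8,8a-hexahydronaphthalen-2(1H)-one; 25 isofraxidin (7-hydroxy-6,8-dimethoxy-2H-chromen-2-one)
Product: 26 7-{[(1R,4aR,8aS)-2,5,5,8a-tetramethyl-6-oxo-1,4,4a,5,6,7,8,8a-octahydronaphthalen-1-yl]methoxy}-6,8-dimethoxy-2H-chromen-2-one
Conditions: PPh3 (1.5 equiv), diisopropyl azodicarboxylate (1.5 equiv), THF, 0 °C → rt
Reagents that add atoms: none
Why: Mitsunobu etherification joins the acidic 7-hydroxycoumarin oxygen to the primary C11 alcohol (activated as its alkoxyphosphonium salt) without touching any stereocenter, the ketone or the trisubstituted alkene.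

**Compound list**

1 | S-ethyl propanethioate | CCC(=O)SCC | starting material
2 | ethyl formate | CCOC=O | starting material
3 | S-ethyl 2-methyl-3-oxopropanethioate | CCSC(=O)C(C)C=O | intermediate
4 | dimethyl 2-methylidenepropanedioate | C=C(C(=O)OC)C(=O)OC | starting material
5 | dimethyl 2-[(2R)-3-(ethylsulfanyl)-2-formyl-2-methyl-3-oxopropyl]propanedioate | CCSC(=O)[C@](C)(CC(C(=O)OC)C(=O)OC)C=O | intermediate
6 | 2,2-dimethylpropane-1,3-diol | OCC(C)(C)CO | starting material
7 | dimethyl 2-[(2R)-2-(5,5-dimethyl-1,3-dioxan-2-yl)-3-(ethylsulfanyl)-2-methyl-3-oxopropyl]propanedioate | CCSC(=O)[C@](C)(CC(C(=O)OC)C(=O)OC)C1OCC(C)(C)CO1 | intermediate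
8 | dimethyl 2-[(2S)-2-(5,5-dimethyl-1,3-dioxan-2-yl)-2-methyl-3-oxopropyl]propanedioate | O=C[C@](C)(CC(C(=O)OC)C(=O)OC)C1OCC(C)(C)CO1 | intermediate
9 | 1-(triphenyl-λ5-phosphanylidene)butan-2-one | CCC(=O)C=P(c1ccccc1)(c1ccccc1)c1ccccc1 | starting material
10 | dimethyl 2-[(2S,3E)-2-(5,5-dimethyl-1,3-dioxan-2-yl)-2-methyl-5-oxohept-3-en-1-yl]propanedioate | CCC(=O)/C=C/[C@](C)(CC(C(=O)OC)C(=O)OC)C1OCC(C)(C)CO1 | intermediate
11 | 2-bromo-2-methylpropanoyl bromide | CC(C)(Br)C(Br)=O | starting material
12 | dimethylketene (2-methylprop-1-en-1-one) | CC(C)=C=O | intermediate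
13 | sodium salt of 10 (carbanion at the malonate carbon C2) | CCC(=O)/C=C/[C@](C)(C[C-](C(=O)OC)C(=O)OC)C1OCC(C)(C)CO1.[Na+] | intermediate
14 | sodium enolate of dimethyl 2-[(2S,3E)-2-(5,5-dimethyl-1,3-dioxan-2-yl)-2-methyl-5-oxohept-3-en-1-yl]-2-(2-methylpropanoyl)propanedioate | CCC(=O)/C=C/[C@](C)(CC(C(=O)OC)(C(=O)OC)C([O-])=C(C)C)C1OCC(C)(C)CO1.[Na+] | intermediate
15 | sodium enolate (2-oxobutyl chain) of 16 | CCC([O-])=C[C@H]1C(C)(C)C(=O)C(C(=O)OC)(C(=O)OC)C[C@]1(C)C1OCC(C)(C)CO1.[Na+] | intermediate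
16 | dimethyl (4R,5S)-5-(5,5-dimethyl-1,3-dioxan-2-yl)-3,3,5-trimethyl-2-oxo-4-(2-oxobutyl)cyclohexane-1,1-dicarboxylate | CCC(=O)C[C@H]1C(C)(C)C(=O)C(C(=O)OC)(C(=O)OC)C[C@]1(C)C1OCC(C)(C)CO1 | intermediate
17 | dimethyl (4R,5S)-5-formyl-3,3,5-trimethyl-2-oxo-4-(2-oxobutyl)cyclohexane-1,1-dicarboxylate | CCC(=O)C[C@H]1C(C)(C)C(=O)C(C(=O)OC)(C(=O)OC)C[C@]1(C)C=O | intermediate
18 | dimethyl (4aR,8aR)-4,4,7,8a-tetramethyl-3,6-dioxo-3,4,4a,5,6,8a-hexahydronaphthalene-2,2(1H)-dicarboxylate | COC(=O)C1(C(=O)OC)C[C@]2(C)C=C(C)C(=O)C[C@H]2C(C)(C)C1=O | intermediate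
19 | bromomagnesium enolate of the 8-ethenyl 6-ketone (dimethyl (4aR,8S,8aS)-6-[(bromomagnesio)oxy]-8-ethenyl-4,4,7,8a-tetramethyl-3-oxo-3,4,4a,5,8,8a-hexahydronaphthalene-2,2(1H)-dicarboxylate) | COC(=O)C1(C(=O)OC)C[C@]2(C)[C@H](C=C)C(C)=C(O[Mg]Br)C[C@H]2C(C)(C)C1=O | intermediate
20 | dimethyl (4aR,8S,8aS)-8-ethenyl-4,4,7,8a-tetramethyl-3-oxo-6-[(trifluoromethanesulfonyl)oxy]-3,4,4a,5,8,8a-hexahydronaphthalene-2,2(1H)-dicarboxylate | COC(=O)C1(C(=O)OC)C[C@]2(C)[C@H](C=C)C(C)=C(OS(=O)(=O)C(F)(F)F)C[C@H]2C(C)(C)C1=O | intermediate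
21 | dimethyl (4aR,8S,8aS)-8-formyl-4,4,7,8a-tetramethyl-3-oxo-6-[(trifluoromethanesulfonyl)oxy]-3,4,4a,5,8,8a-hexahydronaphthalene-2,2(1H)-dicarboxylate | COC(=O)C1(C(=O)OC)C[C@]2(C)[C@H](C=O)C(C)=C(OS(=O)(=O)C(F)(F)F)C[C@H]2C(C)(C)C1=O | intermediate
22 | dimethyl (4aR,8S,8aS)-8-(hydroxymethyl)-4,4,7,8a-tetramethyl-3-oxo-6-[(trifluoromethanesulfonyl)oxy]-3,4,4a,5,8,8a-hexahydronaphthalene-2,2(1H)-dicarboxylate | COC(=O)C1(C(=O)OC)C[C@]2(C)[C@H](CO)C(C)=C(OS(=O)(=O)C(F)(F)F)C[C@H]2C(C)(C)C1=O | intermediate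
23 | dimethyl (4aR,8R,8aS)-8-(hydroxymethyl)-4,4,7,8a-tetramethyl-3-oxo-3,4,4a,5,8,8a-hexahydronaphthalene-2,2(1H)-dicarboxylate | COC(=O)C1(C(=O)OC)C[C@]2(C)[C@H](CO)C(C)=CC[C@H]2C(C)(C)C1=O | intermediate
24 | (4aS,5R,8aR)-5-(hydroxymethyl)-1,1,4a,6-tetramethyl-3,4,4a,5,8,8a-hexahydronaphthalen-2(1H)-one | OC[C@@H]1C(C)=CC[C@H]2C(C)(C)C(=O)CC[C@]12C | intermediate
25 | isofraxidin (7-hydroxy-6,8-dimethoxy-2H-chromen-2-one) | COc1cc2ccc(=O)oc2c(OC)c1O | starting material
26 | 7-{[(1R,4aR,8aS)-2,5,5,8a-tetramethyl-6-oxo-1,4,4a,5,6,7,8,8a-octahydronaphthalen-1-yl]methoxy}-6,8-dimethoxy-2H-chromen-2-one | COc1cc2ccc(=O)oc2c(OC)c1OC[C@@H]1C(C)=CC[C@H]2C(C)(C)C(=O)CC[C@]12C | target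

**Step count**

Total: 13 steps. Longest linear sequence: 12 steps (steps 1–5 and 7–13); step 6 is a one-step side branch.

**Steps most likely to fail**

1. Step 7 (Proposed new method). The ketene may be used up by O-acylation or anionic oligomerisation before ring closure. The Michael addition at the very hindered C5 may be slow enough for proton transfer from the enone α′-position or retro-acylation to win. The facial preference set by the acetal may be too small. Fallback with known chemistry, from 10 back to 16: the sodium malonate of 10 (NaH, THF, 0 °C) is C-acylated with 2-bromo-2-methylpropanoyl bromide 11 to give dimethyl 2-(2-bromo-2-methylpropanoyl)-2-[(2S,3E)-2-(5,5-dimethyl-1,3-dioxan-2-yl)-2-methyl-5-oxohept-3-en-1-yl]propanedioate F1. Its tertiary α-keto radical (Bu3SnH added slowly, azobisisobutyronitrile, benzene, 80 °C) should then close ring A by 6-exo-trig addition to C5 of the enone through the same chair arrangement, and hydrogen transfer to the α-keto radical at C6 gives 16.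

2. Step 2. Uncatalysed addition of the acidic enol to the very reactive acceptor may compete, and the catalyst may distinguish the formyl and thioester groups too weakly, so the enantiomeric purity of the quaternary center may be low. Fallback, from 3 and 4 back to 7: the Michael addition is run without chiral control (Et3N, 5 mol %, CH2Cl2, 0 °C) to give racemic dimethyl 2-[3-(ethylsulfanyl)-2-formyl-2-methyl-3-oxopropyl]propanedioate F2. Acetalization as in step 3 gives racemic dimethyl 2-[2-(5,5-dimethyl-1,3-dioxan-2-yl)-3-(ethylsulfanyl)-2-methyl-3-oxopropyl]propanedioate F3, and the enantiomers are separated by preparative supercritical-fluid chromatography on a chiral stationary phase; the (R)-enantiomer is 7.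

3. Step 9. The cuprate may add 1,2 or not at all at the β-carbon next to the quaternary C10, or O-triflation of the magnesium enolate may be incomplete. Fallback, from 18 back to 23, replacing steps 9–11 by a sigmatropic transfer of C11:
   - Luche reduction (NaBH4, CeCl3·7H2O, MeOH, −78 °C) should give the equatorial allylic alcohol dimethyl (4aR,6S,8aR)-6-hydroxy-4,4,7,8a-tetramethyl-3-oxo-3,4,4a,5,6,8a-hexahydronaphthalene-2,2(1H)-dicarboxylate F4.
   - Mitsunobu inversion (4-nitrobenzoic acid, PPh3, diisopropyl azodicarboxylate) gives dimethyl (4aR,6R,8aR)-4,4,7,8a-tetramethyl-6-[(4-nitrobenzoyl)oxy]-3-oxo-3,4,4a,5,6,8a-hexahydronaphthalene-2,2(1H)-dicarboxylate F5.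
   - Methanolysis (K2CO3, MeOH) gives dimethyl (4aR,6R,8aR)-6-hydroxy-4,4,7,8a-tetramethyl-3-oxo-3,4,4a,5,6,8a-hexahydronaphthalene-2,2(1H)-dicarboxylate F6.
   - O-Alkylation (KH, Bu3SnCH2I, THF) gives dimethyl (4aR,6R,8aR)-4,4,7,8a-tetramethyl-3-oxo-6-[(tributylstannyl)methoxy]-3,4,4a,5,6,8a-hexahydronaphthalene-2,2(1H)-dicarboxylate F7.
   - Tin–lithium exchange (n-BuLi, THF, −78 °C) triggers the [2,3]-Wittig–Still rearrangement, which should deliver CH2OH to C9 on the face that carried the oxygen and move the double bond to C7=C8, giving 23.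

Further compounds
F1 | step 7 | dimethyl 2-(2-bromo-2-methylpropanoyl)-2-[(2S,3E)-2-(5,5-dimethyl-1,3-dioxan-2-yl)-2-methyl-5-oxohept-3-en-1-yl]propanedioate | CCC(=O)/C=C/[C@](C)(CC(C(=O)OC)(C(=O)OC)C(=O)C(C)(C)Br)C1OCC(C)(C)CO1
F2 | step 2 | racemic dimethyl 2-[3-(ethylsulfanyl)-2-formyl-2-methyl-3-oxopropyl]propanedioate | CCSC(=O)C(C)(CC(C(=O)OC)C(=O)OC)C=O
F3 | step 2 | racemic dimethyl 2-[2-(5,5-dimethyl-1,3-dioxan-2-yl)-3-(ethylsulfanyl)-2-methyl-3-oxopropyl]propanedioate | CCSC(=O)C(C)(CC(C(=O)OC)C(=O)OC)C1OCC(C)(C)CO1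
F4 | step 9 | dimethyl (4aR,6S,8aR)-6-hydroxy-4,4,7,8a-tetramethyl-3-oxo-3,4,4a,5,6,8a-hexahydronaphthalene-2,2(1H)-dicarboxylate | COC(=O)C1(C(=O)OC)C[C@]2(C)C=C(C)[C@@H](O)C[C@H]2C(C)(C)C1=O
F5 | step 9 | dimethyl (4aR,6R,8aR)-4,4,7,8a-tetramethyl-6-[(4-nitrobenzoyl)oxy]-3-oxo-3,4,4a,5,6,8a-hexahydronaphthalene-2,2(1H)-dicarboxylate | COC(=O)C1(C(=O)OC)C[C@]2(C)C=C(C)[C@H](OC(=O)c3ccc(cc3)[N+](=O)[O-])C[C@H]2C(C)(C)C1=O
F6 | step 9 | dimethyl (4aR,6R,8aR)-6-hydroxy-4,4,7,8a-tetramethyl-3-oxo-3,4,4a,5,6,8a-hexahydronaphthalene-2,2(1H)-dicarboxylate | COC(=O)C1(C(=O)OC)C[C@]2(C)C=C(C)[C@H](O)C[C@H]2C(C)(C)C1=O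
F7 | step 9 | dimethyl (4aR,6R,8aR)-4,4,7,8a-tetramethyl-3-oxo-6-[(tributylstannyl)methoxy]-3,4,4a,5,6,8a-hexahydronaphthalene-2,2(1H)-dicarboxylate | COC(=O)C1(C(=O)OC)C[C@]2(C)C=C(C)[C@H](OC[Sn](CCCC)(CCCC)CCCC)C[C@H]2C(C)(C)C1=O
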